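In this closed, stirred vessel the solid substrate passes into solution while the gas supplies reagent, and undissolved solid can also consume target already formed.

| flask | solid substrate | gas | remark | time |
|---|---|---|---|---|
| alder | 0.12 M | 29 mM (held) | run made earlier |  |
| cedar | 0.50 M | 29 mM (held) | run made earlier |  |
| flask | 0.25 M | 29 mM (held) |  | 5.0 h |

| run | time / h | target / % |
|---|---|---|
| alder | 0.417 | 92.0 |
| alder | 1.00 | 93.4 |
| alder | 2.00 | 93.4 |
| alder | 3.00 | 93.3 |
| cedar | 0.833 | 51.3 |
| cedar | 1.50 | 50.0 |
| cedar | 2.50 | 48.4 |
| cedar | 3.00 | 49.2 |

(scatter of a reading: 1 percentage point)

- a species is counted by the solid substrate in it: one side product counts as two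
- given per volume of solution although it is solid: solid substrate
- at the start none of reagent is dissolved
- steps under discussion: solid substrate <-> dissolved substrate; dissolved substrate + reagent -> target; solid substrate + target -> side product; gas <-> reagent
- at the start none of the solid substrate is in solution

- target at 5.0 h, in percent of the solid substrate charged
- the change that raises the amount of target at 5.0 h, in percent of the solid substrate charged most ("none" if none brings more than 2 percentage points) (ochre / violet / blue / green / none)
- amount of target at 5.0 h, in percent of the solid substrate charged, after violet

- ochre: doubling the solubility of the solid substrate, all else as stated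
- violet: doubling the saturation concentration of gas, all else as stated
- blue: doubling the transfer coefficient of the gas, all else as stated
- green: doubling the dissolution coefficient of the solid substrate, all else as stated

The alder run holds 93.4 % at 1.00 h and 93.3 % at 3.00 h, and the cedar run reads 51.3 % at 0.833 h and 49.2 % at 3.00 h. So we treat the asked time as an end state, with the charge shared between target and side product.

The question is then how that share moves with the charge. Suppose solid enters solution at a steady rate. Solid and target then both grow with the charge, and the solid lasts in proportion to it, so side product over target should grow with the square of c(solid substrate).

From alder we read 4.99 M⁻² as the loss constant, the share of the charge in side product over the share in target, per square of c(solid substrate). Cedar reads 4.13 M⁻², somewhat lower. For this flask, our own reckoning gives 76.2 % with alder's value and 79.5 % with cedar's, and we expect the target to lie between them.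

The forecast gives 78 %, chooses violet and puts that change at 86 %, with the caution: “The runs don't show which step limits.”

The flask gives 75.1 %. The best change is ochre, worth 7.4 percentage points, while violet adds 2.3 points and reaches 77.4 %.

    solid substrate ⇌ dissolved substrate, rate k1*(cs1 - [dissolved substrate]) while solid is left; crystals form when [dissolved substrate] > cs1 (solubility = 17.0 mM, k = 0.0210 s⁻¹)
    dissolved substrate + reagent → target (k = 6.50 M⁻¹ s⁻¹)
    solid substrate + target → side product (k = 0.00530 M⁻¹ s⁻¹)
    gas ⇌ reagent, rate k4*(csat - [reagent]) (kL = 0.0150 s⁻¹)

Read back through the loss constant, the flask's target gives 5.30 M⁻², above alder's value. Alder's loss constant, applied to a neighbour flask charged with 0.10 M, gives 95.2 %, and that neighbour flask stands at 94.7 %.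

The data are simulated for an exercise, noise included.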